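**Retrosynthetic overview**
1. Target 17 ⇐ ester 16 ⇐ C2–C3 bond: axial addition of an acetate silyl ketene acetal to the cyclic peroxycarbenium ion from 3-methoxy-1,2-dioxane 14 (sets C3 cis to the 4-ethyl group).
2. The 1,2-dioxane (the only ring, closed late) ⇐ peroxyacetalisation of the C3 acetal by a tertiary C6 hydroperoxide, itself from Co-catalysed O2/Et3SiH peroxidation of a C6 ethylidene (Wittig on the C6 ketone).
3. Key step: 1,4-dicarbonyl 9 (C3 aldehyde, C6 ketone) ⇐ C4–C5 bond by oxidative umpolung of the butanal enamine (α-formyl cation equivalent) attacked by enolsilane 7; this sets C4.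
4. Ketone 5 ⇐ two Cu/Josiphos conjugate additions (n-BuMgBr to methyl crotonate, EtMgBr to enone 4) set the side-chain methyl and ethyl centres.

Assumption: the hand of each chiral ligand/catalyst (Josiphos in steps 1 and 3, imidazolidinone in step 5) follows the published sense of induction and is confirmed on the first run; the mirror-image ligand is equally available and changes nothing else.

**Route**

Step 1
Reactants: 1 methyl (E)-but-2-enoate
Product: 2 methyl (S)-3-methylheptanoate
Conditions: n-BuMgBr (1.2 equiv), CuBr·SMe2 (1 mol %), (R,S)-Josiphos (1.2 mol %), t-BuOMe, −75 °C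
Reagents that add atoms: n-butylmagnesium bromide, CCCC[Mg]Br
Why: Cu/Josiphos-catalysed asymmetric conjugate addition of a Grignard reagent to an enoate, in which ligand-controlled delivery of butyl to one face of the β-carbon sets the methyl-bearing centre as (S).

Step 2
Reactants: 2 methyl (S)-3-methylheptanoate
Product: 4 (3E,6S)-6-methyldec-3-en-2-one, via (S)-3-methylheptanal 3 (not isolated)
Conditions: DIBAL-H (1.05 equiv), CH2Cl2, −78 °C; then Ph3P=CHC(O)CH3 (1.5 equiv), −78 °C → rt
Reagents that add atoms: 1-(triphenylphosphoranylidene)propan-2-one, CC(=O)C=P(c1ccccc1)(c1ccccc1)c1ccccc1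
Why: One-pot DIBAL half-reduction and (E)-selective Wittig olefination with a stabilised ylide; no new stereocentre is formed and the β-stereocentre cannot epimerise.

Step 3
Reactants: 4 (3E,6S)-6-methyldec-3-en-2-one
Product: 5 (4S,6S)-4-ethyl-6-methyldecan-2-one
Conditions: EtMgBr (1.3 equiv), CuBr·SMe2 (5 mol %), (S,R)-Josiphos (6 mol %), t-BuOMe, −75 °C
Reagents that add atoms: ethylmagnesium bromide, CC[Mg]Br
Why: Second Cu/Josiphos asymmetric conjugate addition, now to an acyclic enone, where the remote methyl centre does not interfere and the ligand hand sets the ethyl-bearing centre as (S).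

Step 4
Reactants: 5 (4S,6S)-4-ethyl-6-methyldecan-2-one
Product: 7 {[(4S,6S)-4-ethyl-6-methyldec-1-en-2-yl]oxy}trimethylsilane, via lithium enolate 6 (not isolated)
Conditions: LDA (1.1 equiv), TMSCl (1.3 equiv, internal quench), THF, −78 °C; non-aqueous work-up
Reagents that add atoms: chlorotrimethylsilane, C[Si](C)(C)Cl
Why: Kinetic enolisation takes the methyl protons rather than the β-branched methylene, and O-silylation gives the terminal silyl enol ether needed as π-nucleophile; no stereocentre is affected.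

Step 5
Reactants: 7 {[(4S,6S)-4-ethyl-6-methyldec-1-en-2-yl]oxy}trimethylsilane, 8 butanal
Product: 9 (2S,6S,8S)-2,6-diethyl-8-methyl-4-oxododecanal
Conditions: 8 (3 equiv), (2R,5R)-5-benzyl-2-tert-butyl-3-methylimidazolidin-4-one·TFA (20 mol %), CAN (2.5 equiv), 2,6-di-tert-butylpyridine (2.5 equiv), H2O (2 equiv), acetone, −20 °C, 24 h
Reagents that add atoms: none
Why: Organo-SOMO α-enolation (oxidative enamine catalysis): one-electron oxidation by CAN turns the chiral butanal enamine into a 3π-electron radical cation, an α-formyl cation (enolonium) equivalent, which the enolsilane attacks on the Re face left open by the benzyl group, joining two normally nucleophilic α-carbons into a 1,4-dicarbonyl and setting the future ring C4 as (S).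

Step 6
Reactants: 9 (2S,6S,8S)-2,6-diethyl-8-methyl-4-oxododecanal
Product: 10 (2S,6S,8S)-2,6-diethyl-1,1-dimethoxy-8-methyldodecan-4-one
Conditions: MeOSiMe3 (2.2 equiv), TMSOTf (2 mol %), CH2Cl2, −78 °C
Reagents that add atoms: methoxytrimethylsilane, CO[Si](C)(C)C
Why: Noyori acetalisation is kinetically selective for the aldehyde over the ketone and, being aprotic and cold, does not epimerise the α-stereocentre or trigger 1,4-dicarbonyl cyclisation.

Step 7
Reactants: 10 (2S,6S,8S)-2,6-diethyl-1,1-dimethoxy-8-methyldodecan-4-one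
Product: 11 (2S,6S,8S)-2,6-diethyl-4-ethylidene-1,1-dimethoxy-8-methyldodecane (E/Z mixture)
Conditions: EtPPh3Br (2.5 equiv), KHMDS (2.4 equiv), THF, 0 °C; then 10, 0 °C → rt
Reagents that add atoms: ethyltriphenylphosphonium bromide, CC[P+](c1ccccc1)(c1ccccc1)c1ccccc1.[Br-]
Why: Wittig olefination of an unhindered dialkyl ketone with a non-stabilised ylide; the acetal is inert and the E/Z ratio is irrelevant because both isomers give the same tertiary radical in step 8.

Step 8
Reactants: 11 (2S,6S,8S)-2,6-diethyl-4-ethylidene-1,1-dimethoxy-8-methyldodecane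
Product: 12 triethyl{[(2S,4S,6S,8S)-2,4,6-triethyl-1,1-dimethoxy-8-methyldodecan-4-yl]peroxy}silane (with its 4-epimer, ca. 1:1)
Conditions: Co(thd)2 (10 mol %), O2 (1 atm), Et3SiH (2 equiv), ClCH2CH2Cl, rt
Reagents that add atoms: dioxygen, O=O; triethylsilane, CC[SiH](CC)CC
Why: Mukaiyama–Isayama hydroperoxysilylation, in which Co–H hydrogen-atom transfer gives the Markovnikov tertiary radical that traps O2 and is silylated; the radical is planar, so the new quaternary centre (ring C6) forms as both epimers, which are carried on and separated at 16.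

Step 9
Reactants: 12 triethyl{[(2S,4S,6S,8S)-2,4,6-triethyl-1,1-dimethoxy-8-methyldodecan-4-yl]peroxy}silane
Product: 14 (3R,4S,6S)-4,6-diethyl-6-[(2S,4S)-2-ethyl-4-methyloctyl]-3-methoxy-1,2-dioxane, via hydroperoxide 13 (not isolated)
Conditions: TsOH·H2O (10 mol %), MeOH/CH2Cl2 (1:4), 0 °C → rt
Reagents that add atoms: none
Why: Acidic methanolysis cleaves the Si–OO bond and the hydroperoxide closes the six-membered ring by transacetalisation (cyclic peroxyacetal formation), the anomeric centre equilibrating mainly to axial OMe while no other stereocentre is touched.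

Step 10
Reactants: 14 (3R,4S,6S)-4,6-diethyl-6-[(2S,4S)-2-ethyl-4-methyloctyl]-3-methoxy-1,2-dioxane
Product: 16 methyl 2-[(3S,4S,6S)-4,6-diethyl-6-[(2S,4S)-2-ethyl-4-methyloctyl]-1,2-dioxan-3-yl]acetate, via peroxycarbenium ion 15 (not isolated)
Conditions: CH2=C(OMe)OTBS (3 equiv), TMSOTf (20 mol %), CH2Cl2, −78 °C; preparative HPLC to remove the 6-epimer
Reagents that add atoms: tert-butyl[(1-methoxyethenyl)oxy]dimethylsilane, C=C(OC)O[Si](C)(C)C(C)(C)C
Why: Lewis-acid substitution of a peroxyacetal (Mukaiyama-type addition to a peroxycarbenium ion), whose half-chair is locked by the equatorial 4-ethyl group and the 6,6-disubstitution so that the ketene acetal adds axially, anti to the axial C6 substituent, placing CH2CO2Me cis to 4-Et (3S) from either anomer.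

Step 11
Reactants: 16 methyl 2-[(3S,4S,6S)-4,6-diethyl-6-[(2S,4S)-2-ethyl-4-methyloctyl]-1,2-dioxan-3-yl]acetate
Product: 17 2-[(3S,4S,6S)-4,6-diethyl-6-[(2S,4S)-2-ethyl-4-methyloctyl]-1,2-dioxan-3-yl]acetic acid
Conditions: LiOH·H2O (3 equiv), THF/H2O (3:1), 0 °C → rt; then 1 M HCl to pH 3
Reagents that add atoms: lithium hydroxide, [Li+].[OH-]
Why: Saponification of the methyl ester, which at 0 °C is faster than β-elimination of the peroxide, followed by mild acidification that leaves the O–O bond and all stereocentres untouched.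

**Compound list**
1 | methyl (E)-but-2-enoate | C/C=C/C(=O)OC | starting material
2 | methyl (S)-3-methylheptanoate | CCCC[C@H](C)CC(=O)OC | intermediate
3 | (S)-3-methylheptanal | CCCC[C@H](C)CC=O | intermediate
4 | (3E,6S)-6-methyldec-3-en-2-one | CCCC[C@H](C)C/C=C/C(C)=O | intermediate
5 | (4S,6S)-4-ethyl-6-methyldecan-2-one | CCCC[C@H](C)C[C@H](CC)CC(C)=O | intermediate
6 | lithium (4S,6S)-4-ethyl-6-methyldec-1-en-2-olate | CCCC[C@H](C)C[C@H](CC)CC(=C)[O-].[Li+] | intermediate
7 | {[(4S,6S)-4-ethyl-6-methyldec-1-en-2-yl]oxy}trimethylsilane | CCCC[C@H](C)C[C@H](CC)CC(=C)O[Si](C)(C)C | intermediate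
8 | butanal | CCCC=O | starting material
9 | (2S,6S,8S)-2,6-diethyl-8-methyl-4-oxododecanal | CCCC[C@H](C)C[C@H](CC)CC(=O)C[C@H](CC)C=O | intermediate
10 | (2S,6S,8S)-2,6-diethyl-1,1-dimethoxy-8-methyldodecan-4-one | CCCC[C@H](C)C[C@H](CC)CC(=O)C[C@H](CC)C(OC)OC | intermediate
11 | (2S,6S,8S)-2,6-diethyl-4-ethylidene-1,1-dimethoxy-8-methyldodecane (E/Z mixture) | CCCC[C@H](C)C[C@H](CC)CC(=CC)C[C@H](CC)C(OC)OC | intermediate
12 | triethyl{[(2S,4S,6S,8S)-2,4,6-triethyl-1,1-dimethoxy-8-methyldodecan-4-yl]peroxy}silane (desired epimer shown; carried with its 4-epimer) | CCCC[C@H](C)C[C@H](CC)C[C@@](OO[Si](CC)(CC)CC)(CC)C[C@H](CC)C(OC)OC | intermediate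
13 | (2S,4S,6S,8S)-2,4,6-triethyl-4-hydroperoxy-1,1-dimethoxy-8-methyldodecane | CCCC[C@H](C)C[C@H](CC)C[C@@](OO)(CC)C[C@H](CC)C(OC)OC | intermediate
14 | (3R,4S,6S)-4,6-diethyl-6-[(2S,4S)-2-ethyl-4-methyloctyl]-3-methoxy-1,2-dioxane (major anomer; carried with its 6-epimer) | CCCC[C@H](C)C[C@H](CC)C[C@@]1(CC)C[C@H](CC)[C@H](OC)OO1 | intermediate
15 | (4S,6S)-4,6-diethyl-6-[(2S,4S)-2-ethyl-4-methyloctyl]-5,6-dihydro-4H-1,2-dioxin-2-ium (peroxycarbenium ion) | CCCC[C@H](C)C[C@H](CC)C[C@@]1(CC)C[C@H](CC)C=[O+]O1 | intermediate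
16 | methyl 2-[(3S,4S,6S)-4,6-diethyl-6-[(2S,4S)-2-ethyl-4-methyloctyl]-1,2-dioxan-3-yl]acetate | CCCC[C@H](C)C[C@H](CC)C[C@@]1(CC)C[C@H](CC)[C@H](CC(=O)OC)OO1 | intermediate
17 | 2-[(3S,4S,6S)-4,6-diethyl-6-[(2S,4S)-2-ethyl-4-methyloctyl]-1,2-dioxan-3-yl]acetic acid | CCCC[C@H](C)C[C@H](CC)C[C@@]1(CC)C[C@H](CC)[C@H](CC(=O)O)OO1 | target

**Step count**
Total steps: 11. Longest linear sequence: 11 (1 → 17; butanal 8 enters at step 5).

**Three steps most likely to fail**

Step 5. A primary-alkyl enolsilane is at the edge of what the CAN-mediated enolation tolerates; it may hydrolyse back to 5 (recoverable) before it couples. The fallback sets out from 7 and comes back at 9. NBS (THF, 0 °C) converts 7 into (4S,6S)-1-bromo-4-ethyl-6-methyldecan-2-one F1. F1 and butanal 8 are then coupled by photoredox/enamine catalysis (fac-Ir(ppy)3, the antipode of 2-tert-butyl-3,5-dimethylimidazolidin-4-one triflate that leaves the enamine Re face open, 2,6-lutidine, DMF, blue light). Here the polarity is reversed on the ketone partner instead: its electrophilic α-keto radical adds to the nucleophilic chiral enamine and gives 9 directly.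

Step 8. The radical peroxidation gives no control at C6, so half the material is the wrong epimer, and the epimers must separate at 16. The fallback sets out from 10 and comes back at 14. EtMgBr/CeCl3 (THF, −78 °C) adds to the ketone to give (2S,6S,8S)-2,4,6-triethyl-1,1-dimethoxy-8-methyldodecan-4-ol F2. Acid-catalysed perhydrolysis (50% H2O2, cat. H2SO4, Et2O, 0 °C; SN1 at the tertiary carbon) then gives hydroperoxide 13, which closes to 14 in MeOH/TsOH as in step 9. This replaces the radical chemistry by ionic chemistry if the cobalt step is low-yielding, but it also gives both C6 epimers; I have no short stereospecific alternative for this centre.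

Step 10. The peroxycarbenium ion may fragment, and the C3 selectivity rests on a stereoelectronic model, not on a close precedent with a 4-alkyl neighbour. The fallback sets out from 14 and comes back at 17. Allyltrimethylsilane, the most dependable π-nucleophile for such cations (SnCl4, CH2Cl2, −78 °C), gives (3S,4S,6S)-4,6-diethyl-6-[(2S,4S)-2-ethyl-4-methyloctyl]-3-(prop-2-en-1-yl)-1,2-dioxane F3 by the same axial attack. Ozonolysis (O3, CH2Cl2, −78 °C; Me2S) gives 2-[(3S,4S,6S)-4,6-diethyl-6-[(2S,4S)-2-ethyl-4-methyloctyl]-1,2-dioxan-3-yl]acetaldehyde F4. Pinnick oxidation (NaClO2, NaH2PO4, 2-methyl-2-butene) then gives 17, without exposing a β-peroxy ester to base.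

Further compounds
F1 | step 5 | (4S,6S)-1-bromo-4-ethyl-6-methyldecan-2-one | CCCC[C@H](C)C[C@H](CC)CC(=O)CBr
F2 | step 8 | (2S,6S,8S)-2,4,6-triethyl-1,1-dimethoxy-8-methyldodecan-4-ol (both C4 epimers) | CCCC[C@H](C)C[C@H](CC)CC(O)(CC)C[C@H](CC)C(OC)OC
F3 | step 10 | (3S,4S,6S)-4,6-diethyl-6-[(2S,4S)-2-ethyl-4-methyloctyl]-3-(prop-2-en-1-yl)-1,2-dioxane | CCCC[C@H](C)C[C@H](CC)C[C@@]1(CC)C[C@H](CC)[C@H](CC=C)OO1
F4 | step 10 | 2-[(3S,4S,6S)-4,6-diethyl-6-[(2S,4S)-2-ethyl-4-methyloctyl]-1,2-dioxan-3-yl]acetaldehyde | CCCC[C@H](C)C[C@H](CC)C[C@@]1(CC)C[C@H](CC)[C@H](CC=O)OO1
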